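The plan disconnects the C9–O bond of the syn C9/C11 diol (chain numbered from the lactone carbonyl C1: ring carbinol C5, Z-alkene C6=C7, carbinols C9, C11, C13). These two oxygens fit a 1,3-dioxane chair in which phenyl, the C9 substituent and the C11 substituent are all equatorial, so C9 can be set by equilibration. In one operation Re2O7 shifts a primary C7 allylic hydroxyl to C9 and benzaldehyde dimethyl acetal traps the syn isomer. This forms one ring, three C–O bonds and two stereocentres. The precursor is a C7–C15 non-2-ene-1,5-diol with free C7 and C11 hydroxyls and a C13 silyl ether. The vinyl group released is then extended to the Z-alkenyl dihydropyranone.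

Key step: step 6

Remark on the chemistry: (−)-Ipc2BOMe is the reagent of the (+)-α-pinene series and (+)-Ipc2BOMe that of the (−)-α-pinene series. Compound 11 is drawn as its E isomer, but the E/Z mixture from step 5 is carried on because step 6 erases this geometry. TBSO = tert-butyldimethylsilyloxy. Atom labels C1–C15 follow the target numbering above.

Step 1
Reactants: 1 3-phenylpropanal; 2 allylmagnesium bromide
Product: 4 (3R)-1-phenylhex-5-en-3-ol, via borinate ester 3 (not isolated)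
Conditions: (−)-Ipc2BOMe, 2, Et2O, 0 °C to rt; 1, −78 °C; then 3 M NaOH, 30% H2O2, rt
Reagents that add atoms: none
Why: Brown asymmetric allylboration, in which the allylborane made from (−)-Ipc2BOMe reacts through a closed chair transition state on the Si face of the aldehyde, sets C13 as R under reagent control, and oxidative work-up frees the alcohol from 3.

Step 2
Reactants: 4 (3R)-1-phenylhex-5-en-3-ol
Product: 5 (3R)-3-(TBSO)-1-phenylhex-5-ene
Conditions: TBSCl, imidazole, DMF, rt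
Reagents that add atoms: tert-butyldimethylsilyl chloride, C[Si](C)(Cl)C(C)(C)C
Why: Imidazole-promoted silylation of a secondary alcohol masks O13 so that it cannot compete for the acetal in step 6, and it touches no stereocentre.

Step 3
Reactants: 5 (3R)-3-(TBSO)-1-phenylhex-5-ene
Product: 7 (3R)-3-(TBSO)-5-phenylpentanal, via secondary ozonide 6 (not isolated)
Conditions: O3, CH2Cl2, −78 °C; PPh3, −78 °C to rt
Reagents that add atoms: ozone, [O-][O+]=O
Why: Ozonolysis with reductive work-up cleaves the only alkene (the arene reacts far more slowly) and gives the C11 aldehyde without disturbing the β-silyloxy centre.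

Step 4
Reactants: 7 (3R)-3-(TBSO)-5-phenylpentanal; 2 allylmagnesium bromide
Product: 9 (4R,6R)-6-(TBSO)-8-phenyloct-1-en-4-ol, via borinate ester 8 (not isolated)
Conditions: (+)-Ipc2BOMe, 2, Et2O, 0 °C to rt; 7, −78 °C; then 3 M NaOH, 30% H2O2, rt
Reagents that add atoms: none
Why: A second Brown allylboration with the enantiomeric reagent attacks the Re face of 7, so reagent control overrides the weak bias of the β-silyloxy group and sets C11 anti to C13.

Step 5
Reactants: 9 (4R,6R)-6-(TBSO)-8-phenyloct-1-en-4-ol; 10 (Z)-but-2-ene-1,4-diol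
Product: 11 (2E,5R,7R)-7-(TBSO)-9-phenylnon-2-ene-1,5-diol
Conditions: 10 (excess), second-generation Hoveyda–Grubbs catalyst RuCl2(H2IMes)(=CH-C6H4-2-OiPr) (3 mol %), CH2Cl2, 40 °C
Reagents that add atoms: none
Why: Olefin cross metathesis of a terminal alkene with an excess of a symmetrical allylic diol adds C7 as a primary allylic alcohol, tolerates free hydroxyls, and its E/Z outcome does not matter for step 6.

Step 6
Reactants: 11 (2E,5R,7R)-7-(TBSO)-9-phenylnon-2-ene-1,5-diol; 12 benzaldehyde dimethyl acetal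
Product: 16 (2S,4S,6R)-6-[(2R)-2-(TBSO)-4-phenylbutyl]-2-phenyl-4-vinyl-1,3-dioxane, via C7 perrhenate ester 13 (not isolated), via transposed 1-ene-3,5-diol 14 (not isolated), via O11 oxocarbenium ion 15 (not isolated)
Conditions: Re2O7 (5 mol %), 12 (1.5 equiv), CH2Cl2, 0 °C to rt; Et3N quench
Reagents that add atoms: none
Why: Re2O7 esterifies the C7 hydroxyl to perrhenate 13 (heptavalent rhenium), which passes through a chair-like six-membered [3,3] transition state that exchanges the C7–O bond for a C9–O bond and moves the alkene to C7=C8, so that both C9 epimers of 14 form reversibly. The acidic rhenium species also activates 12, O11 is turned into the benzylic oxocarbenium ion 15, and the C9 hydroxyl closes the 1,3-dioxane by 6-endo-trig attack (the C=O+ bond lies inside the new ring), a closure open only to the transposed isomer because the C7 hydroxyl would have to form an eight-membered ring. The closest known reaction type is the Re2O7-catalysed 1,3-transposition of allylic alcohols intercepted by a neighbouring hydroxyl as a syn benzylidene acetal. C9 is controlled thermodynamically by the existing C11 centre, because transposition and acetal exchange stay reversible and the anti epimer, whose dioxane would carry an axial substituent, is fed back into the equilibrium, and the acetal carbon is controlled in the same way by the equatorial preference of phenyl. The step needs positional selectivity for C9, syn selectivity and no participation of O13, which are secured by ring size, by the triequatorial chair and by the C13 silyl ether, while the alkene geometry of 11 is erased and need not be defined. Low catalyst loading, low temperature and an amine quench should keep the TBS ether and the unstabilised allyl system from ionising.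

Step 7
Reactants: 16 (2S,4S,6R)-6-[(2R)-2-(TBSO)-4-phenylbutyl]-2-phenyl-4-vinyl-1,3-dioxane
Product: 18 2-{(2R,4R,6R)-6-[(2R)-2-(TBSO)-4-phenylbutyl]-2-phenyl-1,3-dioxan-4-yl}ethanol, via B-alkyl-9-BBN adduct 17 (not isolated)
Conditions: 9-BBN, THF, 0 °C to rt; then 3 M NaOH, 30% H2O2, 0 °C to rt
Reagents that add atoms: hydrogen peroxide, OO
Why: Hydroboration–oxidation with bulky 9-BBN places boron only on terminal C7, remote from the C9–O bond so that no β-alkoxy elimination is possible, and alkaline peroxide replaces boron by hydroxyl while the acetal and silyl ether are inert to base.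

Step 8
Reactants: 18 2-{(2R,4R,6R)-6-[(2R)-2-(TBSO)-4-phenylbutyl]-2-phenyl-1,3-dioxan-4-yl}ethanol
Product: 19 2-{(2S,4S,6R)-6-[(2R)-2-(TBSO)-4-phenylbutyl]-2-phenyl-1,3-dioxan-4-yl}acetaldehyde
Conditions: Dess–Martin periodinane, NaHCO3, CH2Cl2, 0 °C to rt
Reagents that add atoms: none
Why: Buffered Dess–Martin oxidation stops at the aldehyde and, being non-basic, avoids β-elimination of the C9 acetal oxygen (the descriptors change only through priority, not in space).

Step 9
Reactants: 19 2-{(2S,4S,6R)-6-[(2R)-2-(TBSO)-4-phenylbutyl]-2-phenyl-1,3-dioxan-4-yl}acetaldehyde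
Product: 20 (2R,4R,6R)-6-[(2R)-2-(TBSO)-4-phenylbutyl]-2-phenyl-4-(prop-2-yn-1-yl)-1,3-dioxane
Conditions: dimethyl (1-diazo-2-oxopropyl)phosphonate, K2CO3, MeOH/THF, 0 °C to rt
Reagents that add atoms: dimethyl (1-diazo-2-oxopropyl)phosphonate, COP(=O)(OC)C(=[N+]=[N-])C(C)=O
Why: Seyferth–Gilbert homologation in its Ohira–Bestmann form adds C6 and converts the aldehyde into the terminal alkyne under K2CO3/MeOH, a base mild enough for β-alkoxy aldehydes.

Step 10
Reactants: 20 (2R,4R,6R)-6-[(2R)-2-(TBSO)-4-phenylbutyl]-2-phenyl-4-(prop-2-yn-1-yl)-1,3-dioxane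
Product: 22 4-{(2R,4R,6R)-6-[(2R)-2-(TBSO)-4-phenylbutyl]-2-phenyl-1,3-dioxan-4-yl}but-2-ynal, via lithium acetylide 21 (not isolated)
Conditions: n-BuLi, THF, −78 °C; DMF, −78 to 0 °C; inverse quench into cold aq KH2PO4
Reagents that add atoms: N,N-dimethylformamide, CN(C)C=O
Why: Deprotonation of the terminal alkyne and formylation of acetylide 21 with DMF adds C5, and the buffered inverse quench releases the ynal without base-induced isomerisation.

Step 11
Reactants: 22 4-{(2R,4R,6R)-6-[(2R)-2-(TBSO)-4-phenylbutyl]-2-phenyl-1,3-dioxan-4-yl}but-2-ynal; 2 allylmagnesium bromide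
Product: 24 (4S)-7-{(2R,4R,6R)-6-[(2R)-2-(TBSO)-4-phenylbutyl]-2-phenyl-1,3-dioxan-4-yl}hept-1-en-5-yn-4-ol, via borinate ester 23 (not isolated)
Conditions: (−)-Ipc2BOMe, 2, Et2O, 0 °C to rt; 22, −78 °C; then 3 M NaOH, 30% H2O2, 0 °C to rt
Reagents that add atoms: none
Why: A third Brown allylboration, again with the (−)-Ipc2BOMe-derived reagent, adds allyl to the Si face of the ynal through a closed chair transition state and sets C5 as S, with the remote dioxane centres exerting no influence.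

Step 12
Reactants: 24 (4S)-7-{(2R,4R,6R)-6-[(2R)-2-(TBSO)-4-phenylbutyl]-2-phenyl-1,3-dioxan-4-yl}hept-1-en-5-yn-4-ol
Product: 25 (4S,5Z)-7-{(2R,4R,6R)-6-[(2R)-2-(TBSO)-4-phenylbutyl]-2-phenyl-1,3-dioxan-4-yl}hepta-1,5-dien-4-ol
Conditions: H2 (1 atm), Lindlar catalyst (Pd on CaCO3 poisoned with Pb(OAc)2), quinoline, EtOAc, rt, stopped after one equivalent of H2
Reagents that add atoms: none
Why: Lindlar semihydrogenation delivers H2 syn to the strongly adsorbed alkyne and so fixes the Z geometry at C6=C7, while quinoline poisoning and the stop at one equivalent should spare the terminal alkene.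

Step 13
Reactants: 25 (4S,5Z)-7-{(2R,4R,6R)-6-[(2R)-2-(TBSO)-4-phenylbutyl]-2-phenyl-1,3-dioxan-4-yl}hepta-1,5-dien-4-ol; 26 acryloyl chloride
Product: 27 (4S,5Z)-7-{(2R,4R,6R)-6-[(2R)-2-(TBSO)-4-phenylbutyl]-2-phenyl-1,3-dioxan-4-yl}hepta-1,5-dien-4-yl prop-2-enoate
Conditions: 26, iPr2NEt, CH2Cl2, −20 to 0 °C
Reagents that add atoms: none
Why: O-acylation of the secondary allylic alcohol with an acid chloride and a hindered amine takes place at oxygen and therefore retains C5.

Step 14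
Reactants: 27 (4S,5Z)-7-{(2R,4R,6R)-6-[(2R)-2-(TBSO)-4-phenylbutyl]-2-phenyl-1,3-dioxan-4-yl}hepta-1,5-dien-4-yl prop-2-enoate
Product: 28 (6S)-6-[(1Z)-3-{(2R,4R,6R)-6-[(2R)-2-(TBSO)-4-phenylbutyl]-2-phenyl-1,3-dioxan-4-yl}prop-1-en-1-yl]-5,6-dihydro-2H-pyran-2-one
Conditions: first-generation Grubbs catalyst RuCl2(=CHPh)(PCy3)2 (10 mol %), CH2Cl2 (dilute), reflux
Reagents that add atoms: none
Why: In this ring-closing metathesis the catalyst loads onto the terminal alkene and closes the six-membered enoate ring on the acrylate with loss of ethene, the ring enforces the cis C2=C3 geometry, and the C6=C7 alkene stays out because the loaded carbene could only close a four-membered ring with it.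

Step 15
Reactants: 28 (6S)-6-[(1Z)-3-{(2R,4R,6R)-6-[(2R)-2-(TBSO)-4-phenylbutyl]-2-phenyl-1,3-dioxan-4-yl}prop-1-en-1-yl]-5,6-dihydro-2H-pyran-2-one
Product: 29 (6S)-6-[(1Z,4R,6S,8R)-4,6,8-trihydroxy-10-phenyldec-1-en-1-yl]-5,6-dihydro-2H-pyran-2-one
Conditions: 2 M aq HCl, THF, 0 °C to rt
Reagents that add atoms: none
Why: Acid hydrolysis removes the benzylidene acetal and the secondary TBS ether in one operation without breaking a C–O bond at any stereocentre, and any lactone opened reversibly should reclose because the Z-hydroxy acid lactonises spontaneously.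

Compound list
1 | 3-phenylpropanal | O=CCCc1ccccc1 | starting material
2 | allylmagnesium bromide | C=CC[Mg]Br | starting material
3 | diisopinocampheylborinate of 4 (Ipc groups of the (+)-α-pinene series; not isolated) | C=CC[C@H](OB([C@@H]1C[C@@H]2C[C@H]([C@H]1C)C2(C)C)[C@@H]1C[C@@H]2C[C@H]([C@H]1C)C2(C)C)CCc1ccccc1 | intermediate
4 | (3R)-1-phenylhex-5-en-3-ol | C=CC[C@H](O)CCc1ccccc1 | intermediate
5 | (3R)-3-(TBSO)-1-phenylhex-5-ene | C=CC[C@H](O[Si](C)(C)C(C)(C)C)CCc1ccccc1 | intermediate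
6 | secondary ozonide of 5 (3-substituted 1,2,4-trioxolane, ring carbon unassigned; not isolated) | C1OC(C[C@H](O[Si](C)(C)C(C)(C)C)CCc2ccccc2)OO1 | intermediate
7 | (3R)-3-(TBSO)-5-phenylpentanal | O=CC[C@H](O[Si](C)(C)C(C)(C)C)CCc1ccccc1 | intermediate
8 | diisopinocampheylborinate of 9 (Ipc groups of the (−)-α-pinene series; not isolated) | C=CC[C@@H](OB([C@H]1C[C@H]2C[C@@H]([C@@H]1C)C2(C)C)[C@H]1C[C@H]2C[C@@H]([C@@H]1C)C2(C)C)C[C@H](O[Si](C)(C)C(C)(C)C)CCc1ccccc1 | intermediate
9 | (4R,6R)-6-(TBSO)-8-phenyloct-1-en-4-ol (C11/C13 anti) | C=CC[C@@H](O)C[C@H](O[Si](C)(C)C(C)(C)C)CCc1ccccc1 | intermediate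
10 | (Z)-but-2-ene-1,4-diol | OC/C=C\CO | starting material
11 | (2E,5R,7R)-7-(TBSO)-9-phenylnon-2-ene-1,5-diol | OC/C=C/C[C@@H](O)C[C@H](O[Si](C)(C)C(C)(C)C)CCc1ccccc1 | intermediate
12 | benzaldehyde dimethyl acetal | COC(OC)c1ccccc1 | starting material
13 | C7 perrhenate ester of 11 (not isolated) | O=[Re](=O)(=O)OC/C=C/C[C@@H](O)C[C@H](O[Si](C)(C)C(C)(C)C)CCc1ccccc1 | intermediate
14 | (5R,7R)-7-(TBSO)-9-phenylnon-1-ene-3,5-diol, both epimers at C9 of the target numbering (not isolated) | C=CC(O)C[C@@H](O)C[C@H](O[Si](C)(C)C(C)(C)C)CCc1ccccc1 | intermediate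
15 | O11 benzylic oxocarbenium ion of the syn epimer of 14 (not isolated) | C=C[C@@H](O)C[C@H](C[C@H](O[Si](C)(C)C(C)(C)C)CCc1ccccc1)[O+]=Cc1ccccc1 | intermediate
16 | (2S,4S,6R)-6-[(2R)-2-(TBSO)-4-phenylbutyl]-2-phenyl-4-vinyl-1,3-dioxane (all-cis, triequatorial) | C=C[C@@H]1C[C@H](C[C@H](O[Si](C)(C)C(C)(C)C)CCc2ccccc2)O[C@H](c2ccccc2)O1 | intermediate
17 | B-alkyl-9-borabicyclo[3.3.1]nonane with boron on C7 of 16 (not isolated) | C(C[C@@H]1C[C@H](C[C@H](O[Si](C)(C)C(C)(C)C)CCc2ccccc2)O[C@H](c2ccccc2)O1)B1C2CCCC1CCC2 | intermediate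
18 | 2-{(2R,4R,6R)-6-[(2R)-2-(TBSO)-4-phenylbutyl]-2-phenyl-1,3-dioxan-4-yl}ethanol (all-cis dioxane) | OCC[C@@H]1C[C@H](C[C@H](O[Si](C)(C)C(C)(C)C)CCc2ccccc2)O[C@H](c2ccccc2)O1 | intermediate
19 | 2-{(2S,4S,6R)-6-[(2R)-2-(TBSO)-4-phenylbutyl]-2-phenyl-1,3-dioxan-4-yl}acetaldehyde (all-cis dioxane) | O=CC[C@@H]1C[C@H](C[C@H](O[Si](C)(C)C(C)(C)C)CCc2ccccc2)O[C@H](c2ccccc2)O1 | intermediate
20 | (2R,4R,6R)-6-[(2R)-2-(TBSO)-4-phenylbutyl]-2-phenyl-4-(prop-2-yn-1-yl)-1,3-dioxane | C#CC[C@@H]1C[C@H](C[C@H](O[Si](C)(C)C(C)(C)C)CCc2ccccc2)O[C@H](c2ccccc2)O1 | intermediate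
21 | lithium acetylide of 20 (not isolated) | [Li]C#CC[C@@H]1C[C@H](C[C@H](O[Si](C)(C)C(C)(C)C)CCc2ccccc2)O[C@H](c2ccccc2)O1 | intermediate
22 | 4-{(2R,4R,6R)-6-[(2R)-2-(TBSO)-4-phenylbutyl]-2-phenyl-1,3-dioxan-4-yl}but-2-ynal | O=CC#CC[C@@H]1C[C@H](C[C@H](O[Si](C)(C)C(C)(C)C)CCc2ccccc2)O[C@H](c2ccccc2)O1 | intermediate
23 | diisopinocampheylborinate of 24 (Ipc groups of the (+)-α-pinene series; not isolated) | C=CC[C@H](OB([C@@H]1C[C@@H]2C[C@H]([C@H]1C)C2(C)C)[C@@H]1C[C@@H]2C[C@H]([C@H]1C)C2(C)C)C#CC[C@@H]1C[C@H](C[C@H](O[Si](C)(C)C(C)(C)C)CCc2ccccc2)O[C@H](c2ccccc2)O1 | intermediate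
24 | (4S)-7-{(2R,4R,6R)-6-[(2R)-2-(TBSO)-4-phenylbutyl]-2-phenyl-1,3-dioxan-4-yl}hept-1-en-5-yn-4-ol | C=CC[C@H](O)C#CC[C@@H]1C[C@H](C[C@H](O[Si](C)(C)C(C)(C)C)CCc2ccccc2)O[C@H](c2ccccc2)O1 | intermediate
25 | (4S,5Z)-7-{(2R,4R,6R)-6-[(2R)-2-(TBSO)-4-phenylbutyl]-2-phenyl-1,3-dioxan-4-yl}hepta-1,5-dien-4-ol | C=CC[C@H](O)/C=C\C[C@@H]1C[C@H](C[C@H](O[Si](C)(C)C(C)(C)C)CCc2ccccc2)O[C@H](c2ccccc2)O1 | intermediate
26 | acryloyl chloride | C=CC(=O)Cl | starting material
27 | (4S,5Z)-7-{(2R,4R,6R)-6-[(2R)-2-(TBSO)-4-phenylbutyl]-2-phenyl-1,3-dioxan-4-yl}hepta-1,5-dien-4-yl prop-2-enoate | C=CC[C@H](OC(=O)C=C)/C=C\C[C@@H]1C[C@H](C[C@H](O[Si](C)(C)C(C)(C)C)CCc2ccccc2)O[C@H](c2ccccc2)O1 | intermediate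
28 | (6S)-6-[(1Z)-3-{(2R,4R,6R)-6-[(2R)-2-(TBSO)-4-phenylbutyl]-2-phenyl-1,3-dioxan-4-yl}prop-1-en-1-yl]-5,6-dihydro-2H-pyran-2-one | O=C1C=CC[C@@H](/C=C\C[C@@H]2C[C@H](C[C@H](O[Si](C)(C)C(C)(C)C)CCc3ccccc3)O[C@H](c3ccccc3)O2)O1 | intermediate
29 | (6S)-6-[(1Z,4R,6S,8R)-4,6,8-trihydroxy-10-phenyldec-1-en-1-yl]-5,6-dihydro-2H-pyran-2-one | O=C1C=CC[C@@H](/C=C\C[C@@H](O)C[C@@H](O)C[C@H](O)CCc2ccccc2)O1 | target

Total step count: 15. Longest linear sequence: 15 steps (1 to 29).

Steps most likely to fail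

Step 6 (key step).
- **What may go wrong:** acid-induced loss of the C13 silyl group followed by acetal scrambling, dehydrative etherification between O11 and C7, or incomplete equilibration of the C9 epimers.
- **Fallback:** it makes the C9–O bond by conjugate addition instead of transposition and sets out from 9.
- Cross metathesis of 9 with methyl acrylate (second-generation Hoveyda–Grubbs catalyst, CH2Cl2, 40 °C) gives methyl (2E,5R,7R)-7-(TBSO)-5-hydroxy-9-phenylnon-2-enoate F1.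
- Benzaldehyde and KOtBu added in portions (THF, 0 °C) convert the C11 hydroxyl into a hemiacetal alkoxide. This adds reversibly to C9 (oxa-Michael reaction under thermodynamic control) and gives the all-cis ester methyl 2-{(2S,4S,6R)-6-[(2R)-2-(TBSO)-4-phenylbutyl]-2-phenyl-1,3-dioxan-4-yl}acetate F2.
- DIBAL-H (CH2Cl2, −78 °C) reduces F2 to aldehyde 19, where the route is rejoined.

Step 12.
- **What may go wrong:** over-reduction of the terminal alkene or of the new Z-alkene, or Z to E isomerisation on the catalyst surface.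
- **Fallback:** it uses neither an alkyne nor hydrogen and sets out from 19.
- Still–Gennari olefination ((CF3CH2O)2P(O)CH2CO2Me, KHMDS, 18-crown-6, THF, −78 °C) gives methyl (2Z)-4-{(2R,4R,6R)-6-[(2R)-2-(TBSO)-4-phenylbutyl]-2-phenyl-1,3-dioxan-4-yl}but-2-enoate F3.
- DIBAL-H (CH2Cl2, −78 °C) gives (2Z)-4-{(2R,4R,6R)-6-[(2R)-2-(TBSO)-4-phenylbutyl]-2-phenyl-1,3-dioxan-4-yl}but-2-en-1-ol F4.
- Buffered Dess–Martin oxidation gives (2Z)-4-{(2R,4R,6R)-6-[(2R)-2-(TBSO)-4-phenylbutyl]-2-phenyl-1,3-dioxan-4-yl}but-2-enal F5, which is used at once.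
- Brown allylboration with the reagent from (−)-Ipc2BOMe and 2 (Et2O, −78 °C) gives the diisopinocampheylborinate of 25 F6.
- Alkaline peroxide then releases dienol 25, where the route is rejoined.

Step 15.
- **What may go wrong:** slow acetal hydrolysis that forces long acid exposure, during which ionisation of the allylic C5–O bond with capture by the freed C9 hydroxyl, or Z to E isomerisation, may set in.
- **Fallback:** it works stepwise without aqueous mineral acid and sets out from 28.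
- HF·pyridine buffered with pyridine (THF, 0 °C) removes the silyl group and gives (6S)-6-[(1Z)-3-{(2R,4R,6S)-6-[(2R)-2-hydroxy-4-phenylbutyl]-2-phenyl-1,3-dioxan-4-yl}prop-1-en-1-yl]-5,6-dihydro-2H-pyran-2-one F7.
- Buffered thiol exchange (EtSH, Zn(OTf)2, NaHCO3, CH2Cl2, rt) then transfers the benzylidene carbon to sulfur and frees the target 29.

Further compounds
F1 | step 6 | methyl (2E,5R,7R)-7-(TBSO)-5-hydroxy-9-phenylnon-2-enoate | COC(=O)/C=C/C[C@@H](O)C[C@H](O[Si](C)(C)C(C)(C)C)CCc1ccccc1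
F2 | step 6 | methyl 2-{(2S,4S,6R)-6-[(2R)-2-(TBSO)-4-phenylbutyl]-2-phenyl-1,3-dioxan-4-yl}acetate | COC(=O)C[C@@H]1C[C@H](C[C@H](O[Si](C)(C)C(C)(C)C)CCc2ccccc2)O[C@H](c2ccccc2)O1
F3 | step 12 | methyl (2Z)-4-{(2R,4R,6R)-6-[(2R)-2-(TBSO)-4-phenylbutyl]-2-phenyl-1,3-dioxan-4-yl}but-2-enoate | COC(=O)/C=C\C[C@@H]1C[C@H](C[C@H](O[Si](C)(C)C(C)(C)C)CCc2ccccc2)O[C@H](c2ccccc2)O1
F4 | step 12 | (2Z)-4-{(2R,4R,6R)-6-[(2R)-2-(TBSO)-4-phenylbutyl]-2-phenyl-1,3-dioxan-4-yl}but-2-en-1-ol | OC/C=C\C[C@@H]1C[C@H](C[C@H](O[Si](C)(C)C(C)(C)C)CCc2ccccc2)O[C@H](c2ccccc2)O1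
F5 | step 12 | (2Z)-4-{(2R,4R,6R)-6-[(2R)-2-(TBSO)-4-phenylbutyl]-2-phenyl-1,3-dioxan-4-yl}but-2-enal | O=C/C=C\C[C@@H]1C[C@H](C[C@H](O[Si](C)(C)C(C)(C)C)CCc2ccccc2)O[C@H](c2ccccc2)O1
F6 | step 12 | diisopinocampheylborinate of 25 (Ipc groups of the (+)-α-pinene series) | C=CC[C@H](OB([C@@H]1C[C@@H]2C[C@H]([C@H]1C)C2(C)C)[C@@H]1C[C@@H]2C[C@H]([C@H]1C)C2(C)C)/C=C\C[C@@H]1C[C@H](C[C@H](O[Si](C)(C)C(C)(C)C)CCc2ccccc2)O[C@H](c2ccccc2)O1
F7 | step 15 | (6S)-6-[(1Z)-3-{(2R,4R,6S)-6-[(2R)-2-hydroxy-4-phenylbutyl]-2-phenyl-1,3-dioxan-4-yl}prop-1-en-1-yl]-5,6-dihydro-2H-pyran-2-one | O=C1C=CC[C@@H](/C=C\C[C@@H]2C[C@H](C[C@H](O)CCc3ccccc3)O[C@H](c3ccccc3)O2)O1
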